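A direct plan would acylate 4-methylresorcinol A1 with homosyringic acid A2 to the deoxybenzoin A3 and close ring C with a one-carbon unit to the 5-unsubstituted isoflavone A4.
It would then mask both phenols as pivalates to give the dipivalate A5, introduce the 5-methoxy group by carbonyl-directed C–H methoxylation with Pd(OAc)2 and K2S2O8 in methanol to give the 5-methoxy dipivalate A6, and cleave the esters.
Weakest would be the late C5–H methoxylation: it has no precedent on a chromone, must metalate the peri C–H crowded by the 6-methyl group, and exposes the electron-rich ring B and the benzylic methyl group to persulfate on the most advanced material.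
Second would be the pivaloylation and its removal: two operations on the complete skeleton that add no complexity and serve only that oxidation.
Third would be the one-flask acylation and formylation in BF3·OEt2 and MsCl with three free phenols, where O-sulfonylation can compete and the polar triphenol is hard to purify.

Plan of the new route:
The retrosynthesis cuts O1–C2 and then, in one stroke, O1–C8a and C4–C4a. This gives a ring A aryne (C4a≡C8a) and a ring B acid that already carries C2, C3 and C4 as a 3-methoxyacrylic acid.
Feature used: in ring A, O1 and the C4 carbonyl sit on the neighbouring carbons C8a and C4a, C5 beside C4a bears OMe, and C8 beside C8a bears only H. One carboxylate can therefore deliver both substituents across the triple bond, and the C5 methoxy group decides that oxygen goes to C8a and the acyl carbon to C4a.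
Order of rings: ring B receives its complete three-carbon chain first. Ring A, built from a 2-methylresorcinol unit, enters last as an aryne with only two oxygens and gains its third oxygen (O1) from the carboxylate in the flask in which ring C closes. The direct plan instead joins rings A and B first and adds C2 afterwards.
No C–H oxidation is needed, since the 5-methoxy group is present from step 1. No oxidant meets the isoflavone. The only masking groups are two benzyl ethers placed on starting materials and removed together at the end.
The target has no stereocentre.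
Key step: step 8

Assumption: 13, 14 and 16 are drawn as the E enol ethers expected from O-methylation of enolate 12 (whose geometry is left open); the configuration is lost when C2 enters ring C, so either isomer would serve.

Step 1
Reactants: 1 2,4-dihydroxy-3-methylbenzaldehyde
Product: 3 4-(benzyloxy)-2-methoxy-3-methylbenzaldehyde, via 4-(benzyloxy)-2-hydroxy-3-methylbenzaldehyde 2 (not isolated)
Conditions: BnBr (1.05 equiv), NaHCO3 (1.5 equiv), KI (10 mol %), MeCN, 80 °C, 16 h; then K2CO3 (2.5 equiv), MeI (3 equiv), 45 °C (sealed), 12 h
Reagents that add atoms: benzyl bromide, BrCc1ccccc1; iodomethane, CI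
Why: Williamson ether synthesis in two stages, in which the weak base should benzylate only the 4-OH because the 2-OH is held in a hydrogen bond to the formyl group, and the stronger base then methylates that chelated 2-OH, so the aldehyde differentiates the two oxygens that become O7 and O5.

Step 2
Reactants: 3 4-(benzyloxy)-2-methoxy-3-methylbenzaldehyde
Product: 5 4-(benzyloxy)-2-methoxy-3-methylphenol, via 4-(benzyloxy)-2-methoxy-3-methylphenyl formate 4 (not isolated)
Conditions: mCPBA (1.2 equiv), CH2Cl2, 0 °C → rt, 6 h; aq Na2S2O3/NaHCO3 wash; then K2CO3 (0.2 equiv), MeOH, rt, 1 h, Ar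
Reagents that add atoms: 3-chloroperoxybenzoic acid, O=C(OO)c1cccc(Cl)c1
Why: Baeyer–Villiger (Dakin-type) oxidation, in which the aryl group enriched by the ortho-methoxy and para-benzyloxy groups should migrate in preference to hydride, followed by methanolysis of the formate to free the phenol on the carbon that becomes C4a.

Step 3
Reactants: 5 4-(benzyloxy)-2-methoxy-3-methylphenol
Product: 6 4-(benzyloxy)-6-bromo-2-methoxy-3-methylphenol
Conditions: NBS (1.0 equiv), i-Pr2NH (10 mol %), CH2Cl2, −78 → 0 °C, 2 h
Reagents that add atoms: N-bromosuccinimide, O=C1CCC(=O)N1Br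
Why: Amine-catalysed ortho-bromination of a phenol (electrophilic aromatic substitution), in which the N-bromoamine is delivered through a hydrogen bond to the free OH whose para position is blocked, so bromine should enter C6 (the future C8a) and not C5, which is activated only by the benzyloxy group and by a 2-methoxy group twisted out of conjugation by its two neighbours.

Step 4
Reactants: 6 4-(benzyloxy)-6-bromo-2-methoxy-3-methylphenol
Product: 9 4-(benzyloxy)-2-methoxy-3-methyl-6-(trimethylsilyl)phenyl trifluoromethanesulfonate, via aryl trimethylsilyl ether 7 (not isolated), via lithium 2-silylphenolate 8 (not isolated)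
Conditions: HMDS (1.0 equiv), THF, 70 °C, 2 h, then evaporate; n-BuLi (1.1 equiv), THF, −100 → −78 °C, 30 min; Tf2O (1.2 equiv), −100 → −78 °C; aq NaHCO3
Reagents that add atoms: hexamethyldisilazane, C[Si](C)(C)N[Si](C)(C)C; trifluoromethanesulfonic anhydride, O=S(=O)(OS(=O)(=O)C(F)(F)F)C(F)(F)F
Why: O-silylation, bromine–lithium exchange and retro-Brook 1,3 O→C silyl shift should give the ortho-silyl phenolate, which is trapped as its triflate, the standard sequence to ortho-silylaryl triflates from 2-bromophenols (known for 2-bromo-6-methoxyphenol), and the benzyl ether is not deprotonated at −78 °C or below.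

Step 5
Reactants: 10 2-(4-hydroxy-3,5-dimethoxyphenyl)acetic acid (homosyringic acid)
Product: 11 benzyl 2-[4-(benzyloxy)-3,5-dimethoxyphenyl]acetate
Conditions: BnBr (2.3 equiv), K2CO3 (3 equiv), DMF, 60 °C, 12 h
Reagents that add atoms: benzyl bromide, BrCc1ccccc1
Why: Double O-alkylation (Williamson ether synthesis and carboxylate alkylation) masks the ring B phenol, which would otherwise add to the aryne, and gives an ester that can be formylated.

Step 6
Reactants: 11 benzyl 2-[4-(benzyloxy)-3,5-dimethoxyphenyl]acetate
Product: 13 benzyl (E)-2-[4-(benzyloxy)-3,5-dimethoxyphenyl]-3-methoxyprop-2-enoate, via sodium enolate of the formyl ester 12 (not isolated)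
Conditions: NaH (2.2 equiv), HCO2Bn (4 equiv), THF, 0 °C → rt, 12 h; then DMF, Me2SO4 (2.5 equiv), rt, 4 h
Reagents that add atoms: benzyl formate, O=COCc1ccccc1; dimethyl sulfate, COS(=O)(=O)OC
Why: Crossed Claisen condensation of the ester enolate with a formate (the benzyl ester, so that the ester group is not scrambled) and O-methylation of the resulting enolate by the hard electrophile, the classical entry to 3-methoxyacrylates, which installs the future C2 with its leaving group.

Step 7
Reactants: 13 benzyl (E)-2-[4-(benzyloxy)-3,5-dimethoxyphenyl]-3-methoxyprop-2-enoate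
Product: 14 (E)-2-[4-(benzyloxy)-3,5-dimethoxyphenyl]-3-methoxyprop-2-enoic acid
Conditions: LiOH·H2O (3 equiv), THF/MeOH/H2O 3:1:1, 40 °C, 8 h; then 1 M HCl to pH 3, 0 °C
Reagents that add atoms: lithium hydroxide, [Li+].[OH-]
Why: Saponification, in which hydroxide should attack the ester carbonyl in preference to the donor-substituted β-carbon, as in the known hydrolysis of 3-methoxyacrylate esters to their acids, while the aryl benzyl ether is stable to base.

Step 8
Reactants: 9 4-(benzyloxy)-2-methoxy-3-methyl-6-(trimethylsilyl)phenyl trifluoromethanesulfonate; 14 (E)-2-[4-(benzyloxy)-3,5-dimethoxyphenyl]-3-methoxyprop-2-enoic acid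
Product: 17 7-(benzyloxy)-3-[4-(benzyloxy)-3,5-dimethoxyphenyl]-5-methoxy-6-methyl-4H-chromen-4-one, via 5-(benzyloxy)-3-methoxy-4-methylbenzyne 15 (not isolated), via caesium 2-acylphenolate 16 (not isolated)
Conditions: 14 (1.0 equiv), 9 (1.5 equiv), CsF (4 equiv), THF, 125 °C (sealed tube), 24 h
Reagents that add atoms: none
Why: Proposed new method: fluoride removes the silyl group of 9 and triflate leaves to give aryne 15, whose triple bond C4a≡C8a is polarised by the inductively withdrawing C5 methoxy group, so that the carboxylate of 14 should add through oxygen at the distal carbon C8a (beside C8–H) and place the carbanion on C4a, beside the methoxy group. The carbanion should then attack the ester carbonyl in the manner of an anionic ortho-Fries shift (four-membered transition state), which forms C4–C4a and releases phenolate 16 with O1 on C8a. Ring C should close by 6-endo-trig conjugate addition of O1 to C2 followed by loss of methoxide, an addition–elimination at a vinylogous ester that ends in the pyranone and consumes the phenolate before it can add to a second aryne. The closest known reaction type is the CsF-promoted insertion of arynes into the C–O bond of carboxylic acids, which gives ortho-hydroxyaryl ketones from simple acids and 4-chromanones from acrylic acids by the same acyl shift and oxa-Michael closure; not yet shown are a 3-alkoxyacrylic acid that delivers the chromone oxidation level directly and a tetrasubstituted aryne. Two selectivities are needed: the site of addition to the aryne, secured by the C5 methoxy group (which the C6 methyl group turns toward C4a) against the much weaker opposite bias of the C7 benzyloxy group, and acyl shift in preference to attack of the carbanion on C2 (which would give a 3-arylcoumarin), secured by the Z conformation of the aryl ester, which holds C2 away from C4a, and by the donor methoxy group on C2. No stereocentre is formed, and the benzyl ethers, the only other functional groups, are inert to fluoride at 125 °C.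

Step 9
Reactants: 17 7-(benzyloxy)-3-[4-(benzyloxy)-3,5-dimethoxyphenyl]-5-methoxy-6-methyl-4H-chromen-4-one
Product: 18 7-hydroxy-3-(4-hydroxy-3,5-dimethoxyphenyl)-5-methoxy-6-methyl-4H-chromen-4-one (target)
Conditions: H2 (1 atm), Pd/C (10 wt % palladium metal on carbon, 10 mol % Pd), EtOAc/MeOH 1:1, rt, 3 h, stopped at full conversion
Reagents that add atoms: none
Why: Hydrogenolysis of the two aryl benzyl ethers over palladium on carbon, routinely used on benzyl-protected isoflavones, should leave the vinylogous ester double bond C2=C3 and the three methyl ethers untouched at 1 atm and room temperature.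

Compound list
1 | 2,4-dihydroxy-3-methylbenzaldehyde | Cc1c(O)ccc(C=O)c1O | starting material
2 | 4-(benzyloxy)-2-hydroxy-3-methylbenzaldehyde | Cc1c(OCc2ccccc2)ccc(C=O)c1O | intermediate
3 | 4-(benzyloxy)-2-methoxy-3-methylbenzaldehyde | COc1c(C=O)ccc(OCc2ccccc2)c1C | intermediate
4 | 4-(benzyloxy)-2-methoxy-3-methylphenyl formate | COc1c(OC=O)ccc(OCc2ccccc2)c1C | intermediate
5 | 4-(benzyloxy)-2-methoxy-3-methylphenol | COc1c(O)ccc(OCc2ccccc2)c1C | intermediate
6 | 4-(benzyloxy)-6-bromo-2-methoxy-3-methylphenol | COc1c(O)c(Br)cc(OCc2ccccc2)c1C | intermediate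
7 | [4-(benzyloxy)-6-bromo-2-methoxy-3-methylphenoxy]trimethylsilane | COc1c(O[Si](C)(C)C)c(Br)cc(OCc2ccccc2)c1C | intermediate
8 | lithium 4-(benzyloxy)-2-methoxy-3-methyl-6-(trimethylsilyl)phenolate | [Li+].[O-]c1c(OC)c(C)c(OCc2ccccc2)cc1[Si](C)(C)C | intermediate
9 | 4-(benzyloxy)-2-methoxy-3-methyl-6-(trimethylsilyl)phenyl trifluoromethanesulfonate | COc1c(OS(=O)(=O)C(F)(F)F)c([Si](C)(C)C)cc(OCc2ccccc2)c1C | intermediate
10 | 2-(4-hydroxy-3,5-dimethoxyphenyl)acetic acid (homosyringic acid) | COc1cc(CC(=O)O)cc(OC)c1O | starting material
11 | benzyl 2-[4-(benzyloxy)-3,5-dimethoxyphenyl]acetate | COc1cc(CC(=O)OCc2ccccc2)cc(OC)c1OCc1ccccc1 | intermediate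
12 | sodium 3-(benzyloxy)-2-[4-(benzyloxy)-3,5-dimethoxyphenyl]-3-oxoprop-1-en-1-olate | [Na+].[O-]C=C(C(=O)OCc1ccccc1)c1cc(OC)c(OCc2ccccc2)c(OC)c1 | intermediate
13 | benzyl (E)-2-[4-(benzyloxy)-3,5-dimethoxyphenyl]-3-methoxyprop-2-enoate | CO/C=C(\c1cc(OC)c(OCc2ccccc2)c(OC)c1)C(=O)OCc1ccccc1 | intermediate
14 | (E)-2-[4-(benzyloxy)-3,5-dimethoxyphenyl]-3-methoxyprop-2-enoic acid | CO/C=C(\c1cc(OC)c(OCc2ccccc2)c(OC)c1)C(=O)O | intermediate
15 | 5-(benzyloxy)-3-methoxy-4-methylbenzyne (1,2-didehydrobenzene) | COC1=C(C)C(OCc2ccccc2)=CC#C1 | intermediate
16 | caesium 5-(benzyloxy)-2-{(E)-2-[4-(benzyloxy)-3,5-dimethoxyphenyl]-3-methoxyprop-2-enoyl}-3-methoxy-4-methylphenolate | [Cs+].[O-]c1cc(OCc2ccccc2)c(C)c(OC)c1C(=O)/C(=C/OC)c1cc(OC)c(OCc2ccccc2)c(OC)c1 | intermediate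
17 | 7-(benzyloxy)-3-[4-(benzyloxy)-3,5-dimethoxyphenyl]-5-methoxy-6-methyl-4H-chromen-4-one | COc1cc(-c2coc3cc(OCc4ccccc4)c(C)c(OC)c3c2=O)cc(OC)c1OCc1ccccc1 | intermediate
18 | 7-hydroxy-3-(4-hydroxy-3,5-dimethoxyphenyl)-5-methoxy-6-methyl-4H-chromen-4-one | COc1cc(-c2coc3cc(O)c(C)c(OC)c3c2=O)cc(OC)c1O | target

Total step count: 9. Longest linear sequence: 6 (steps 1, 2, 3, 4, 8, 9).

Steps most likely to fail

Step 8 (key step). After the carboxylate has added to the aryne, the aryl carbanion may be protonated before the acyl group shifts, or may add to C2 of the acrylate, and the push–pull acid may lose CO2 under hot fluoride. The fallback sets out from 9 and 11 and comes back at 17. Ester 11 would be saponified (LiOH, THF/H2O) to 2-[4-(benzyloxy)-3,5-dimethoxyphenyl]acetic acid F1, which has neither a Michael acceptor nor an enol ether. With 9 and CsF in THF at 125 °C, the known insertion of an aryne into the C–O bond of a simple carboxylic acid would give, by way of the same aryne 15, the deoxybenzoin 1-[4-(benzyloxy)-6-hydroxy-2-methoxy-3-methylphenyl]-2-[4-(benzyloxy)-3,5-dimethoxyphenyl]ethan-1-one F2. N,N-Dimethylformamide dimethyl acetal in toluene at 100 °C would then add C2 and close ring C to 17. The aryne would still set the ring A pattern, but ring closure would be uncoupled from it.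

Step 3. The bromination may show poor site selectivity (attack beside the benzyloxy group), or the electron-rich hydroquinone monoether may be oxidised instead of substituted. The fallback sets out from 5 and comes back at 9, bypassing step 4 as well. Phenol 5 would be treated with isopropyl isocyanate and Et3N to give 4-(benzyloxy)-2-methoxy-3-methylphenyl N-(propan-2-yl)carbamate F3. N-Silylation in the flask (TMSOTf, TMEDA), lithiation with n-BuLi/TMEDA at −78 °C at the only free position ortho to the carbamate, and quench with TMSCl would give 4-(benzyloxy)-2-methoxy-3-methyl-6-(trimethylsilyl)phenyl N-(propan-2-yl)carbamate F4. DBU and Et2NH in MeCN at 40 °C would release 4-(benzyloxy)-2-methoxy-3-methyl-6-(trimethylsilyl)phenol F5, which PhNTf2 would convert in the same flask into 9. Silicon would thus be placed by directed ortho-metalation, where only one site is open, instead of by an electrophilic substitution.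

Step 9. The C2=C3 double bond may be reduced if the hydrogenation is pushed to cleave the doubly ortho-substituted benzyl ether on ring B. The fallback sets out from 17 and comes back at 18; it makes no new compound, entry F0. The benzyl ethers would be cleaved by acidolysis in CF3CO2H with pentamethylbenzene (10 equiv) as cation scavenger at rt to 50 °C. This is a non-reductive cleavage that cannot touch the double bond, and the non-chelating Brønsted acid should leave the three methyl ethers intact.

Further compounds
F1 | step 8 | 2-[4-(benzyloxy)-3,5-dimethoxyphenyl]acetic acid | COc1cc(CC(=O)O)cc(OC)c1OCc1ccccc1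
F2 | step 8 | 1-[4-(benzyloxy)-6-hydroxy-2-methoxy-3-methylphenyl]-2-[4-(benzyloxy)-3,5-dimethoxyphenyl]ethan-1-one | COc1cc(CC(=O)c2c(O)cc(OCc3ccccc3)c(C)c2OC)cc(OC)c1OCc1ccccc1
F3 | step 3 | 4-(benzyloxy)-2-methoxy-3-methylphenyl N-(propan-2-yl)carbamate | COc1c(OC(=O)NC(C)C)ccc(OCc2ccccc2)c1C
F4 | step 3 | 4-(benzyloxy)-2-methoxy-3-methyl-6-(trimethylsilyl)phenyl N-(propan-2-yl)carbamate | COc1c(OC(=O)NC(C)C)c([Si](C)(C)C)cc(OCc2ccccc2)c1C
F5 | step 3 | 4-(benzyloxy)-2-methoxy-3-methyl-6-(trimethylsilyl)phenol | COc1c(O)c([Si](C)(C)C)cc(OCc2ccccc2)c1C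
F0 | step 9 | none | none
A1 | direct plan | 4-methylbenzene-1,3-diol (4-methylresorcinol) | Cc1ccc(O)cc1O
A2 | direct plan | 2-(4-hydroxy-3,5-dimethoxyphenyl)acetic acid (homosyringic acid) | COc1cc(CC(=O)O)cc(OC)c1O
A3 | direct plan | 1-(2,4-dihydroxy-5-methylphenyl)-2-(4-hydroxy-3,5-dimethoxyphenyl)ethan-1-one | COc1cc(CC(=O)c2cc(C)c(O)cc2O)cc(OC)c1O
A4 | direct plan | 7-hydroxy-3-(4-hydroxy-3,5-dimethoxyphenyl)-6-methyl-4H-chromen-4-one | COc1cc(-c2coc3cc(O)c(C)cc3c2=O)cc(OC)c1O
A5 | direct plan | 3-[3,5-dimethoxy-4-(pivaloyloxy)phenyl]-6-methyl-4-oxo-4H-chromen-7-yl pivalate | COc1cc(-c2coc3cc(OC(=O)C(C)(C)C)c(C)cc3c2=O)cc(OC)c1OC(=O)C(C)(C)C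
A6 | direct plan | 3-[3,5-dimethoxy-4-(pivaloyloxy)phenyl]-5-methoxy-6-methyl-4-oxo-4H-chromen-7-yl pivalate | COc1cc(-c2coc3cc(OC(=O)C(C)(C)C)c(C)c(OC)c3c2=O)cc(OC)c1OC(=O)C(C)(C)C
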